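**Retrosynthetic overview**
1. Chain numbering: C1=C2 vinyl, C3 acyloxy carbon, C4≡C5–C6≡C7 diyne, C8H2, oxirane C9–C10–O, C11–C17 heptyl. The last disconnection is the C5–C6 sp–sp single bond, made by a Cadiot–Chodkiewicz union of bromoalkyne ester 15 (C23) with terminal alkyne 7 (C12), which gives the target directly without protecting groups.
2. Enabling feature: the conjugated 1,3-diyne C4≡C5–C6≡C7. Each half ends in an alkyne carbon, C8H2 insulates the oxirane, and the bromine is placed on C5 so that no copper acetylide can form next to the C3–O ester bond.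
3. Ester half 15: acrolein + the bromomagnesium acetylide of ethynyltrimethylsilane → racemic carbinol → lipase resolution sets C3 → silver-catalysed Si→Br exchange → linoleoyl ester.
4. Epoxide half 7: Sharpless epoxidation of (E)-dec-2-en-1-ol sets C9 and C10 → triflate → lithium silylacetylide displacement → desilylation.
5. Rings: the oxirane is the only ring; it is closed in step 1 and carried unchanged to the end.

Key step: step 9

Remark: the SMILES encodes S at C3 and a trans oxirane with both ring carbons R (not a cis epoxide), and the route is planned for exactly this isomer. (E)-Dec-2-en-1-ol, ethynyltrimethylsilane, acrolein and linoleoyl chloride are taken as purchased.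

**Step 1**
Reactants: 1 (E)-dec-2-en-1-ol
Product: 2 [(2R,3R)-3-heptyloxiran-2-yl]methanol
Conditions: Ti(OiPr)4 (cat.), D-(−)-diethyl tartrate (cat.), t-BuOOH, 4 Å molecular sieves, CH2Cl2, −20 °C
Reagents that add atoms: tert-butyl hydroperoxide, CC(C)(C)OO
Why: Sharpless asymmetric epoxidation of a primary (E)-allylic alcohol is reliable; the D-(−)-tartrate–titanium catalyst should deliver oxygen to the olefin face that gives the (2R,3R)-epoxy alcohol, and the trans relationship of C9 and C10 follows stereospecifically from the E olefin.

**Step 2**
Reactants: 2 [(2R,3R)-3-heptyloxiran-2-yl]methanol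
Product: 3 [(2R,3R)-3-heptyloxiran-2-yl]methyl trifluoromethanesulfonate
Conditions: Tf2O, 2,6-lutidine, CH2Cl2, −78 °C; cold aqueous wash, used at once
Reagents that add atoms: trifluoromethanesulfonic anhydride, O=S(=O)(OS(=O)(=O)C(F)(F)F)C(F)(F)F
Why: Sulfonylation of the primary alcohol with a hindered pyridine base at −78 °C touches no stereocenter and installs a leaving group reactive enough to be displaced at low temperature, where the oxirane is left alone.

**Step 3**
Reactants: 3 [(2R,3R)-3-heptyloxiran-2-yl]methyl trifluoromethanesulfonate; 4 ethynyltrimethylsilane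
Product: 6 {3-[(2R,3R)-3-heptyloxiran-2-yl]prop-1-yn-1-yl}trimethylsilane, via lithium (trimethylsilyl)acetylide 5 (not isolated)
Conditions: 4, n-BuLi, THF, −78 °C; then 3, N,N′-dimethylpropyleneurea, −78 → −30 °C
Reagents that add atoms: none
Why: SN2 alkylation of a lithium acetylide by a primary triflate at −78 °C is much faster than opening of the neighbouring 2,3-disubstituted oxirane, so the C7–C8 bond should form with both oxirane centers unchanged.

**Step 4**
Reactants: 6 {3-[(2R,3R)-3-heptyloxiran-2-yl]prop-1-yn-1-yl}trimethylsilane
Product: 7 (2R,3R)-2-heptyl-3-(prop-2-yn-1-yl)oxirane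
Conditions: K2CO3 (cat.), MeOH, 0 °C
Reagents that add atoms: none
Why: Base-catalysed methanolysis of the C(sp)–Si bond (protodesilylation) is fast at 0 °C and should leave the oxirane and both of its stereocenters untouched.

**Step 5**
Reactants: 8 acrolein; 4 ethynyltrimethylsilane
Product: 11 rac-5-(trimethylsilyl)pent-1-en-4-yn-3-ol, via magnesium acetylide 9 (not isolated), via magnesium alkoxide 10 (not isolated)
Conditions: 4, EtMgBr, THF, 0 °C → room temperature; then 8, −78 → 0 °C; sat. aq. NH4Cl
Reagents that add atoms: none
Why: Grignard 1,2-addition: EtMgBr deprotonates the terminal alkyne to the bromomagnesium acetylide, which should add to the carbonyl of the enal rather than in conjugate fashion at low temperature, and the carbinol center forms as the racemate that is resolved in step 6.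

**Step 6**
Reactants: 11 rac-5-(trimethylsilyl)pent-1-en-4-yn-3-ol
Product: 12 (3S)-5-(trimethylsilyl)pent-1-en-4-yn-3-ol
Conditions: lipase from Pseudomonas fluorescens (Amano lipase AK), vinyl acetate, hexane, room temperature, stopped just past half conversion; chromatography
Reagents that add atoms: none
Why: Lipase-catalysed kinetic resolution by irreversible transesterification: by the empirical size rule for lipases (vinyl as the medium, silylethynyl as the large substituent) the R alcohol should be acetylated and the S alcohol, which carries the C3 configuration of the target, should remain, the assignment to be confirmed by Mosher ester analysis.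

**Step 7**
Reactants: 12 (3S)-5-(trimethylsilyl)pent-1-en-4-yn-3-ol
Product: 13 (3S)-5-bromopent-1-en-4-yn-3-ol
Conditions: NBS, AgNO3 (10 mol %), acetone, room temperature, dark
Reagents that add atoms: N-bromosuccinimide, O=C1CCC(=O)N1Br
Why: Silver-catalysed desilylative bromination: AgNO3 converts the alkynylsilane into a silver acetylide that NBS brominates, giving the 1-bromoalkyne directly without passing through the volatile terminal enynol, and the carbinol center is not involved.

**Step 8**
Reactants: 13 (3S)-5-bromopent-1-en-4-yn-3-ol; 14 (9Z,12Z)-octadeca-9,12-dienoyl chloride (linoleoyl chloride)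
Product: 15 (3S)-5-bromopent-1-en-4-yn-3-yl (9Z,12Z)-octadeca-9,12-dienoate
Conditions: pyridine, 4-(dimethylamino)pyridine (cat.), CH2Cl2, 0 °C
Reagents that add atoms: none
Why: Acylation of a secondary alcohol by an acid chloride with nucleophilic catalysis by 4-(dimethylamino)pyridine forms the ester at oxygen, so C3 keeps its S configuration, and the mild base should leave the bromoalkyne and the skipped Z,Z-diene intact.

**Step 9**
Reactants: 15 (3S)-5-bromopent-1-en-4-yn-3-yl (9Z,12Z)-octadeca-9,12-dienoate; 7 (2R,3R)-2-heptyl-3-(prop-2-yn-1-yl)oxirane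
Product: 16 (3S)-8-[(2R,3R)-3-heptyloxiran-2-yl]oct-1-ene-4,6-diyn-3-yl (9Z,12Z)-octadeca-9,12-dienoate
Conditions: CuCl (10 mol %), NH2OH·HCl (30 mol %), 30 % aq. n-BuNH2, CH2Cl2, 0 °C, argon; 15 added slowly to 7 (1.3 equiv)
Reagents that add atoms: none
Why: Cadiot–Chodkiewicz cross-coupling: CuCl and the amine turn the terminal alkyne of 7 into a monovalent copper acetylide, which adds oxidatively into the C(sp)–Br bond of 15 to give a trivalent copper bis(alkynyl) species whose reductive elimination forms the C5–C6 bond and with it the conjugated diyne, while hydroxylamine keeps copper monovalent and so suppresses oxidative homocoupling. The closest known reaction type is the copper-catalysed coupling of 1-bromoalkynes with terminal alkynes used for unsymmetrical polyacetylenes, including partners that carry an oxirane two carbons from the alkyne or an oxygenated vinyl carbinol carbon next to it. No ring is closed and no stereocenter is created; C3 and the two oxirane carbons are set in steps 6 and 1 and should not be touched, since the amine at 0 °C neither deprotonates C3–H or C8–H2 nor opens the trans oxirane. The first selectivity needed is cross-coupling over homocoupling, secured by pairing one bromoalkyne with one terminal alkyne, by slow addition of 15 to an excess of 7 and by the reducing medium. The second is survival of the allylic–propargylic ester: because the bromine sits on C5, no copper acetylide can form beside the acyloxy group (the path that would ionise it to a copper allenylidene and lead to amination), and a short contact time at 0 °C in a two-phase medium should hold aminolysis back. In one operation the step joins the C23 and C12 halves, creates the diyne and delivers the unprotected target.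

**Compound list**
1 | (E)-dec-2-en-1-ol | CCCCCCC/C=C/CO | starting material
2 | [(2R,3R)-3-heptyloxiran-2-yl]methanol | OC[C@H]1O[C@@H]1CCCCCCC | intermediate
3 | [(2R,3R)-3-heptyloxiran-2-yl]methyl trifluoromethanesulfonate | O=S(=O)(OC[C@H]1O[C@@H]1CCCCCCC)C(F)(F)F | intermediate
4 | ethynyltrimethylsilane | C#C[Si](C)(C)C | starting material
5 | lithium (trimethylsilyl)acetylide | [Li+].[C-]#C[Si](C)(C)C | intermediate
6 | {3-[(2R,3R)-3-heptyloxiran-2-yl]prop-1-yn-1-yl}trimethylsilane | C[Si](C)(C)C#CC[C@H]1O[C@@H]1CCCCCCC | intermediate
7 | (2R,3R)-2-heptyl-3-(prop-2-yn-1-yl)oxirane | C#CC[C@H]1O[C@@H]1CCCCCCC | intermediate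
8 | acrolein (prop-2-enal) | C=CC=O | starting material
9 | bromo[(trimethylsilyl)ethynyl]magnesium | C[Si](C)(C)C#C[Mg]Br | intermediate
10 | bromomagnesium 5-(trimethylsilyl)pent-1-en-4-yn-3-olate (racemic) | C=CC(O[Mg]Br)C#C[Si](C)(C)C | intermediate
11 | rac-5-(trimethylsilyl)pent-1-en-4-yn-3-ol | C=CC(O)C#C[Si](C)(C)C | intermediate
12 | (3S)-5-(trimethylsilyl)pent-1-en-4-yn-3-ol | C=C[C@@H](C#C[Si](C)(C)C)O | intermediate
13 | (3S)-5-bromopent-1-en-4-yn-3-ol | C=C[C@@H](C#CBr)O | intermediate
14 | (9Z,12Z)-octadeca-9,12-dienoyl chloride | CCCCC/C=C\C/C=C\CCCCCCCC(=O)Cl | starting material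
15 | (3S)-5-bromopent-1-en-4-yn-3-yl (9Z,12Z)-octadeca-9,12-dienoate | C=C[C@@H](C#CBr)OC(=O)CCCCCCC/C=C\C/C=C\CCCCC | intermediate
16 | (3S)-8-[(2R,3R)-3-heptyloxiran-2-yl]oct-1-ene-4,6-diyn-3-yl (9Z,12Z)-octadeca-9,12-dienoate | C=C[C@@H](C#CC#CC[C@H]1O[C@@H]1CCCCCCC)OC(=O)CCCCCCC/C=C\C/C=C\CCCCC | target

**Step count**
Total steps: 9. Longest linear sequence: 5 steps (steps 5, 6, 7, 8, 9; the other branch, steps 1 to 4 followed by step 9, is equally long).

**Steps most likely to fail**

1. Step 9. The allylic–propargylic ester may be cleaved by the amine (aminolysis) or ionised with copper assistance during the coupling, and either alkyne may homocouple. Fallback: setting out from 13 and 7, the same copper-catalysed coupling (CuCl, NH2OH·HCl, 30 % aq. n-BuNH2, CH2Cl2, 0 °C) would be run on the free carbinol to give (3S)-8-[(2R,3R)-3-heptyloxiran-2-yl]oct-1-ene-4,6-diyn-3-ol F1. F1 would then be acylated with 14 (pyridine, 4-(dimethylamino)pyridine, CH2Cl2, 0 °C), rejoining the route at 16. The ester is then introduced only after the diyne exists, so the coupling has no ester to lose.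

2. Step 3. The acetylide may open the oxirane, or the epoxy triflate may decompose before substitution occurs. Fallback: setting out from 1, PBr3 (Et2O, 0 °C) would give (2E)-1-bromodec-2-ene F2. Alkylation of lithium acetylide 5 (generated from 4 and n-BuLi as in step 3; CuI cat., THF, −78 → 0 °C) with F2 would give trimethyl[(4E)-dodec-4-en-1-yn-1-yl]silane F3. Shi epoxidation of F3 (the D-fructose-derived ketone 1,2:4,5-di-O-isopropylidene-D-erythro-2,3-hexodiulo-2,6-pyranose, KHSO5 used as the triple salt 2KHSO5·KHSO4·K2SO4, K2CO3, MeCN/dimethoxymethane/water, 0 °C) should give the R,R trans epoxide on the spiro transition-state model, rejoining the route at 6. The oxirane is then made after the C–C bond, so no carbon nucleophile ever meets it.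

3. Step 7. The small bromoalkynol may be lost through volatility and decomposition on isolation, or the vinyl carbinol may be brominated electrophilically. Fallback: setting out from 6 and 12, the roles of the two alkynes are exchanged. Compound 6 would be converted with NBS and AgNO3 (acetone, room temperature) into (2R,3R)-2-(3-bromoprop-2-yn-1-yl)-3-heptyloxirane F4. Compound 12 would be desilylated (K2CO3, MeOH, 0 °C) to (3S)-pent-1-en-4-yn-3-ol F5, kept in solution. The two would be coupled (CuCl, NH2OH·HCl, 30 % aq. n-BuNH2, 0 °C) to (3S)-8-[(2R,3R)-3-heptyloxiran-2-yl]oct-1-ene-4,6-diyn-3-ol F1, and acylation with 14 as above would rejoin the route at 16.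

**Further compounds**
F1 | step 9 | (3S)-8-[(2R,3R)-3-heptyloxiran-2-yl]oct-1-ene-4,6-diyn-3-ol | C=C[C@@H](C#CC#CC[C@H]1O[C@@H]1CCCCCCC)O
F2 | step 3 | (2E)-1-bromodec-2-ene | CCCCCCC/C=C/CBr
F3 | step 3 | trimethyl[(4E)-dodec-4-en-1-yn-1-yl]silane | C[Si](C)(C)C#CC/C=C/CCCCCCC
F4 | step 7 | (2R,3R)-2-(3-bromoprop-2-yn-1-yl)-3-heptyloxirane | BrC#CC[C@H]1O[C@@H]1CCCCCCC
F5 | step 7 | (3S)-pent-1-en-4-yn-3-ol | C=C[C@@H](C#C)O
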